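## Retrosynthetic overview

1. Lindenane numbering is used: cyclopropane C1–C2–C3; ring A C1/C3/C4/C5/C10; ring B C5–C10; lactone C7/C8/O/C12/C11; primes for the second half. Target 22 is the C2-symmetric head-to-head [2+2] dimer (C8–C8′, C9–C9′) of chloranthalactone A 21, so the cyclobutane is made last, by light.
2. 21 goes back to the tricyclic C8 ketone 12. The lactone ring comes from C7 alkylation and oxidative enol-lactonization, and C4=C15 from methylenation of the ketone derived from the C4 carbinol.
3. Ring B of 12 is not closed as a six-membered ring. It grows from the four-membered ring C5–C6–C7–C8 of cyclobutanone 11 when rhodium inserts the isopropenyl carbons C10=C9 into the C5–C8 bond, and the same event closes ring A.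
4. Enabling feature: C8 of ring B is at the ketone level (the O–C8 enol-lactone carbon) and stands 1,4 to the fusion carbon C5. The other two ring-B atoms, C9–C10(C14), are an isopropenyl group. The ring-A atoms C4–C3–C1 form a three-atom tether held rigid by the cis-cyclopropane, and C10 is quaternary, so no β-hydrogen is available.
5. 11 comes from an anti-aldol of cyclobutanone 8 with cis-aldehyde 7, which is made from meso diester 1 by esterase desymmetrization. Ring order: cyclopropane and four-membered ring (bought), rings A + B (step 8), lactone (step 11), cyclobutane (step 15).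

Key step: step 8

Assumption: (R)-DTBM-SEGPHOS is taken as the ligand enantiomer matched to the (2S)-cyclobutanone 11. The ligand only modulates the rate, because every stereocentre of 12 derives from the substrate.

## Route

Step 1
Reactants: 1 dimethyl cis-cyclopropane-1,2-dicarboxylate (meso)
Product: 2 (1S,2R)-2-(methoxycarbonyl)cyclopropane-1-carboxylic acid
Conditions: pig liver esterase, 0.1 M phosphate buffer pH 7 (pH-stat, 1 M NaOH), 25 °C; then HCl to pH 2
Reagents that add atoms: water O
Why: Enzymatic desymmetrization of a meso diester by a carboxylesterase should hydrolyse only the ester on the S-configured ring carbon, which fixes the absolute configuration of C1 and C3, the source of all later stereocentres.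

Step 2
Reactants: 2 (1S,2R)-2-(methoxycarbonyl)cyclopropane-1-carboxylic acid
Product: 4 (1R,5S)-3-oxabicyclo[3.1.0]hexan-2-one, via hydroxy ester 3 (not isolated)
Conditions: BH3·SMe2, THF, 0 °C to rt; MeOH quench; cat. TsOH, CH2Cl2, rt
Reagents that add atoms: none
Why: Chemoselective borane reduction of the acid beside the ester, followed by lactonization of the cis hydroxy ester, differentiates the future C4 (CH2O) from the future C10 (C=O) without touching a stereocentre.

Step 3
Reactants: 4 (1R,5S)-3-oxabicyclo[3.1.0]hexan-2-one
Product: 5 (1R,5S)-2-methyl-3-oxabicyclo[3.1.0]hexan-2-ol (hemiketal)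
Conditions: MeLi (1.05 equiv), Et2O, −78 °C; AcOH quench
Reagents that add atoms: methyllithium [Li]C
Why: Mono-addition of an organolithium to a γ-lactone stops at the tetrahedral alkoxide at low temperature and brings in C14.

Step 4
Reactants: 5 (1R,5S)-2-methyl-3-oxabicyclo[3.1.0]hexan-2-ol
Product: 6 [(1S,2R)-2-(prop-1-en-2-yl)cyclopropyl]methanol
Conditions: Ph3PCH3Br (3 equiv), KOtBu (3 equiv), THF, 0 to 45 °C
Reagents that add atoms: methyltriphenylphosphonium bromide C[P+](c1ccccc1)(c1ccccc1)c1ccccc1.[Br-]
Why: Wittig methylenation drains the hemiketal through its open hydroxy-ketone tautomer and installs C9, and the weakly acidic cyclopropyl C–H keeps the cis relationship intact.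

Step 5
Reactants: 6 [(1S,2R)-2-(prop-1-en-2-yl)cyclopropyl]methanol
Product: 7 (1S,2R)-2-(prop-1-en-2-yl)cyclopropane-1-carbaldehyde
Conditions: (n-Pr)4N[RuO4] (5 mol %), NMO, 4 Å MS, CH2Cl2, 0 °C; used at once
Reagents that add atoms: none
Why: The neutral Ley–Griffith oxidation avoids epimerization, and immediate use keeps the mobile retro-Claisen equilibrium of the cis-vinylcyclopropyl aldehyde harmless.

Step 6
Reactants: 7 (1S,2R)-2-(prop-1-en-2-yl)cyclopropane-1-carbaldehyde; 8 cyclobutanone
Product: 10 (2S)-2-{(S)-hydroxy[(1S,2R)-2-(prop-1-en-2-yl)cyclopropyl]methyl}cyclobutan-1-one, via lithium cyclobutenolate 9 (not isolated)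
Conditions: LDA, THF, −78 °C; then 7, −78 °C, short contact; AcOH quench
Reagents that add atoms: none
Why: In this aldol addition the ring-locked E-enolate should give the anti adduct through a Zimmerman–Traxler chair (C5 relative to C4), and the aldehyde, in its bisected s-trans conformation, is attacked on the face away from the cis isopropenyl group (C4 relative to C3), so both controls converge on the C5 configuration that the target needs.

Step 7
Reactants: 10 anti-aldol
Product: 11 (2S)-2-{(S)-(tert-butyldimethylsilyloxy)[(1S,2R)-2-(prop-1-en-2-yl)cyclopropyl]methyl}cyclobutan-1-one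
Conditions: TBSOTf, 2,6-lutidine, CH2Cl2, −78 to 0 °C
Reagents that add atoms: tert-butyldimethylsilyl triflate CC(C)(C)[Si](C)(C)OS(=O)(=O)C(F)(F)F
Why: Silylation under non-nucleophilic, weakly basic conditions blocks retro-aldol and dehydration and leaves C4 and C5 untouched.

Step 8
Reactants: 11 silyloxy cyclobutanone
Product: 12 tricyclic C8 ketone (4β-OTBS; C2 β; C14 β; H-5 α)
Conditions: [Rh(cod)2]BF4 (10 mol %), (R)-DTBM-SEGPHOS (12 mol %), 1,4-dioxane, 40 °C
Reagents that add atoms: none
Why: Proposed new method: the cationic monovalent-rhodium catalyst adds oxidatively into the proximal acyl–carbon bond C8–C5 of the cyclobutanone to give a five-membered acyl-alkyl rhodacycle of trivalent rhodium, the chelated C10=C9 alkene inserts into the Rh–C5 bond, and C8(acyl)–C9 reductive elimination from the seven-membered rhodacycle releases 12, so the four-membered ring C5–C6–C7–C8 is enlarged by C9 and C10 to ring B. The closest known reaction type is the rhodium-catalysed intramolecular "cut-and-sew" [4+2] coupling of cyclobutanones and benzocyclobutenones with tethered π-systems, established for fused rings from benzocyclobutenone/alkene and 2-tethered cyclobutanone/alkyne pairs but not for a saturated 2-tethered cyclobutanone with an unactivated 1,1-disubstituted alkene next to a cyclopropane. Ring A closes by 5-exo-trig carborhodation (C5–C10 bond) and ring B by acyl–alkyl reductive elimination (C8–C9 bond), a two-carbon ring expansion driven by release of cyclobutanone strain. C5 keeps its configuration because oxidative addition and migratory insertion both go with retention at carbon, and the new quaternary C10 is set by the cis-cyclopropane, since the rhodium-bearing C9 can lie only on the convex α face of the nascent bicyclo[3.1.0]hexane, which leaves C14 β and, with the β C5–C6 bond, gives the trans A/B fusion. The step needs proximal rather than distal C–C cleavage, which the three-atom tether secures by chelation of the alkene, and a rhodium alkyl that cannot decay, which the substrate secures because the Rh–C9 carbon sits next to the quaternary C10 (no β-hydrogen) and is never bonded directly to the cyclopropane. C4 is kept sp3 as the silyl ether because a C4 alkene or ketone cis to the isopropenyl group would open Cope or retro-Claisen channels.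

Step 9
Reactants: 12 tricyclic C8 ketone; 13 ethyl (S)-2-(trifluoromethylsulfonyloxy)propanoate
Product: 15 γ-keto ester (C7-propanoate; epimers at C7 and C11), via lithium C7-enolate 14 (not isolated)
Conditions: LDA, THF, −78 °C; then 13, −78 to −40 °C
Reagents that add atoms: none
Why: Kinetic deprotonation should take place at C7 because C9 is neopentyl next to the quaternary C10, and SN2 alkylation by the reactive α-triflyloxy ester brings in C11–C13, whose two new centres are erased in step 11.

Step 10
Reactants: 15 γ-keto ester
Product: 16 γ-keto acid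
Conditions: LiOH, THF–MeOH–H2O, rt; then 1 M HCl to pH 3, 0 °C
Reagents that add atoms: lithium hydroxide [Li+].[OH-]
Why: Plain saponification spares the hindered secondary silyl ether, and no permanent stereocentre is acidic.

Step 11
Reactants: 16 γ-keto acid
Product: 18 4β-(tert-butyldimethylsilyloxy)-15-norlindena-7(11),8-dien-12,8-olide, via enol lactone 17 (not isolated)
Conditions: Ac2O, NaOAc (cat.), 90 °C; concentrate; then DDQ, 1,4-dioxane, 80 °C
Reagents that add atoms: none
Why: Enol-lactonization of a γ-keto acid followed by DDQ dehydrogenation of the enol ester (hydride abstraction at the allylic C7–H, proton loss from C11) should give the γ-alkylidene butenolide without strong acid and remove the temporary centres C7 and C11.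

Step 12
Reactants: 18 silyloxy dienolide
Product: 19 4β-hydroxy-15-norlindena-7(11),8-dien-12,8-olide
Conditions: HF·pyridine, THF, 0 °C to rt
Reagents that add atoms: none
Why: Fluoride-mediated desilylation in a buffered, non-basic medium spares the base-sensitive enol lactone.

Step 13
Reactants: 19 C4 alcohol
Product: 20 4-oxo-15-norlindena-7(11),8-dien-12,8-olide
Conditions: Dess–Martin periodinane, CH2Cl2, 0 °C to rt
Reagents that add atoms: none
Why: The near-neutral Dess–Martin oxidation removes the temporary C4 centre and should leave the now enolizable C5–H unepimerized.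

Step 14
Reactants: 20 C4 ketone
Product: 21 chloranthalactone A (lindena-4(15),7(11),8-trien-12,8-olide)
Conditions: Zn, CH2Br2, TiCl4 (pre-aged reagent), CH2Cl2–THF, 0 °C to rt
Reagents that add atoms: dibromomethane BrCBr
Why: The Lombardo methylenation uses a non-basic gem-dimetallic reagent that is selective for ketones over lactones, so C15 is installed without epimerization at C5 or opening of the enol lactone.

Step 15
Reactants: 21 chloranthalactone A (two molecules)
Product: 22 target dimer
Conditions: hν (medium-pressure Hg lamp, Pyrex filter), degassed n-hexane, rt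
Reagents that add atoms: none
Why: In this [2+2] photodimerization of the C8=C9 enol-lactone double bond, first bonding at C9–C9′ gives the best-stabilized 1,4-diradical (tertiary, α-oxy, allylic at C8/C8′) and hence the head-to-head adduct, and both monomers can react only through their α faces because C14 and C2 shield the β faces, which sets C8, C9, C8′ and C9′ in the C2-symmetric cis-anti-cis array.

## Compound list

| No. | Name | SMILES | Role |
|---|---|---|---|
| 1 | dimethyl cis-cyclopropane-1,2-dicarboxylate | COC(=O)[C@@H]1C[C@@H]1C(=O)OC | starting material |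
| 2 | (1S,2R)-2-(methoxycarbonyl)cyclopropane-1-carboxylic acid | COC(=O)[C@@H]1C[C@@H]1C(=O)O | intermediate |
| 3 | methyl (1R,2S)-2-(hydroxymethyl)cyclopropane-1-carboxylate | COC(=O)[C@@H]1C[C@@H]1CO | intermediate |
| 4 | (1R,5S)-3-oxabicyclo[3.1.0]hexan-2-one | O=C1OC[C@H]2C[C@@H]12 | intermediate |
| 5 | (1R,5S)-2-methyl-3-oxabicyclo[3.1.0]hexan-2-ol (anomers, in equilibrium with the hydroxy ketone) | CC1(O)OC[C@H]2C[C@@H]12 | intermediate |
| 6 | [(1S,2R)-2-(prop-1-en-2-yl)cyclopropyl]methanol | C=C(C)[C@@H]1C[C@@H]1CO | intermediate |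
| 7 | (1S,2R)-2-(prop-1-en-2-yl)cyclopropane-1-carbaldehyde | C=C(C)[C@@H]1C[C@@H]1C=O | intermediate |
| 8 | cyclobutanone | O=C1CCC1 | starting material |
| 9 | lithium cyclobut-1-en-1-olate | [Li+].[O-]C1=CCC1 | intermediate |
| 10 | (2S)-2-{(S)-hydroxy[(1S,2R)-2-(prop-1-en-2-yl)cyclopropyl]methyl}cyclobutan-1-one | C=C(C)[C@@H]1C[C@@H]1[C@H](O)[C@@H]1CCC1=O | intermediate |
| 11 | (2S)-2-{(S)-(tert-butyldimethylsilyloxy)[(1S,2R)-2-(prop-1-en-2-yl)cyclopropyl]methyl}cyclobutan-1-one | C=C(C)[C@@H]1C[C@@H]1[C@H](O[Si](C)(C)C(C)(C)C)[C@@H]1CCC1=O | intermediate |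
| 12 | 4β-(tert-butyldimethylsilyloxy)-11,12,13,15-tetranorlindenan-8-one (C2 β, C14 β, H-5 α, trans A/B) | CC(C)(C)[Si](C)(C)O[C@H]1[C@H]2C[C@H]2[C@@]2(C)[C@H]1CCC(=O)C2 | intermediate |
| 13 | ethyl (S)-2-(trifluoromethylsulfonyloxy)propanoate | C[C@H](OS(=O)(=O)C(F)(F)F)C(=O)OCC | starting material |
| 14 | lithium C7(8)-enolate of 12 | CC(C)(C)[Si](C)(C)O[C@H]1[C@H]2C[C@H]2[C@@]2(C)[C@H]1CC=C([O-])C2.[Li+] | intermediate |
| 15 | ethyl 2-[4β-(tert-butyldimethylsilyloxy)-8-oxo-tetranorlindenan-7-yl]propanoate (epimers at C7, C11) | CC(C)(C)[Si](C)(C)O[C@H]1[C@H]2C[C@H]2[C@@]2(C)[C@H]1CC(C(C)C(=O)OCC)C(=O)C2 | intermediate |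
| 16 | corresponding γ-keto acid | CC(C)(C)[Si](C)(C)O[C@H]1[C@H]2C[C@H]2[C@@]2(C)[C@H]1CC(C(C)C(=O)O)C(=O)C2 | intermediate |
| 17 | 8(9)-enol lactone of 16 | CC(C)(C)[Si](C)(C)O[C@H]1[C@H]2C[C@H]2[C@@]2(C)[C@H]1CC1C(C)C(=O)OC1=C2 | intermediate |
| 18 | 4β-(tert-butyldimethylsilyloxy)-15-norlindena-7(11),8-dien-12,8-olide | CC(C)(C)[Si](C)(C)O[C@H]1[C@H]2C[C@H]2[C@@]2(C)[C@H]1CC1=C(C)C(=O)OC1=C2 | intermediate |
| 19 | 4β-hydroxy-15-norlindena-7(11),8-dien-12,8-olide | O[C@H]1[C@H]2C[C@H]2[C@@]2(C)[C@H]1CC1=C(C)C(=O)OC1=C2 | intermediate |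
| 20 | 4-oxo-15-norlindena-7(11),8-dien-12,8-olide | O=C1[C@H]2C[C@H]2[C@@]2(C)[C@H]1CC1=C(C)C(=O)OC1=C2 | intermediate |
| 21 | chloranthalactone A | C=C1[C@H]2C[C@H]2[C@@]2(C)[C@H]1CC1=C(C)C(=O)OC1=C2 | intermediate |
| 22 | head-to-head, cis-anti-cis [2+2] dimer of 21 (C8–C8′, C9–C9′) | C=C1[C@H]2C[C@H]2[C@@]2(C)[C@H]1CC1=C(C)C(=O)O[C@]13[C@H]2[C@H]1[C@@]2(C)[C@@H]4C[C@@H]4C(=C)[C@@H]2CC2=C(C)C(=O)O[C@@]213 | target |

Total step count: 15. Longest linear sequence: 15 steps (1 to 22).

## Steps most likely to fail

**Step 8.**
- What may go wrong: rhodium may add oxidatively into the vinylcyclopropane instead of the cyclobutanone. Distal C–C cleavage may be followed by decarbonylation. The silyloxy group may be lost by β-elimination from the C5–rhodium alkyl. Insertion of the hindered alkene may be too slow.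
- Fallback (known chemistry, sets out from 7, comes back at 12): the four-to-six enlargement is done stepwise through a ketene cycloaddition. Aldehyde 7 is added to the lithium dienolate of methyl crotonate (LDA, THF, −78 °C, α-selective aldol) to give methyl 2-ethenyl-3-hydroxy-3-[(1S,2R)-2-(prop-1-en-2-yl)cyclopropyl]propanoate F1. This is silylated (TBSOTf, 2,6-lutidine) to the silyl ether F2 and saponified (LiOH) to the acid F3. Oxalyl chloride gives the acid chloride F4, and slow addition of this to Et3N in refluxing toluene generates the vinylketene F5. It closes by the known intramolecular ketene–alkene [2+2] cycloaddition, with the ketene carbonyl carbon bonding to the CH2 terminus on the convex face, to the 5-vinyl cyclobutanone F6, which already holds ring A, C10 and a four-membered ring C5–C8–C9–C10. Direct irradiation (300 nm, benzene) then brings about the known 1,3-acyl shift of a β,γ-unsaturated ketone. C8 moves from C5 to C7, which enlarges that four-membered ring by C6 and C7 to the cyclohex-3-enone F7. Hydrogenation (H2, Pd/C, EtOAc) from the open α face sets H-5 α and gives 12.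

**Step 6.**
- What may go wrong: the cyclobutanone enolate may self-condense. Anti selectivity may erode through reversible lithium aldolate formation. The aldehyde may epimerize or drift to its valence tautomer before it is captured.
- Fallback (sets out from 7 and 8, comes back at 10): the preformed metal enolate under substrate control is replaced by enamine catalysis under catalyst control. L-proline (30 mol %) is used in DMSO at rt with cyclobutanone in excess. By the Houk–List model its hydrogen-bonded transition state delivers the (2S)-anti adduct, which is the sense matched to the facial bias of the aldehyde. No strong base is present, and the aldehyde is drawn continuously from its equilibrium. This fallback makes no compound outside the list (F0).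

**Step 14.**
- What may go wrong: the reagent may attack the enol lactone. Methylenation may be sluggish at the C4 carbonyl, which is flanked by two methine carbons. C5 may epimerize during a long reaction.
- Fallback (sets out from 12, comes back at 21): C15 is installed before the lactone exists. Ketone 12 is protected (1,2-bis(trimethylsilyloxy)ethane, cat. TMSOTf, CH2Cl2, −78 °C) as the C8 dioxolane F8. This is desilylated (TBAF, THF) to the alcohol F9, oxidized (Dess–Martin periodinane) to the C4 ketone F10 and methylenated by a Wittig reaction (Ph3P=CH2, THF, 0 °C) to the methylene ketal F11. Mild hydrolysis (PPTS, wet acetone, rt) gives the methylene ketone F12. It is then alkylated with 13 as in step 9 to the keto ester F13, saponified to the keto acid F14, and taken through the enol lactone F15 (Ac2O, cat. NaOAc) and DDQ as in step 11 to 21.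

## Further compounds

F1 | step 8 | methyl 2-ethenyl-3-hydroxy-3-[(1S,2R)-2-(prop-1-en-2-yl)cyclopropyl]propanoate (3S; epimers at C2) | C=C(C)[C@@H]1C[C@@H]1[C@H](O)C(C=C)C(=O)OC
F2 | step 8 | tert-butyldimethylsilyl ether of F1 | C=C(C)[C@@H]1C[C@@H]1[C@H](O[Si](C)(C)C(C)(C)C)C(C=C)C(=O)OC
F3 | step 8 | carboxylic acid from F2 | C=C(C)[C@@H]1C[C@@H]1[C@H](O[Si](C)(C)C(C)(C)C)C(C=C)C(=O)O
F4 | step 8 | acid chloride from F3 | C=C(C)[C@@H]1C[C@@H]1[C@H](O[Si](C)(C)C(C)(C)C)C(C=C)C(=O)Cl
F5 | step 8 | vinylketene from F4 | C=C(C)[C@@H]1C[C@@H]1[C@H](O[Si](C)(C)C(C)(C)C)C(C=C)=C=O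
F6 | step 8 | 5β-vinyl cyclobutanone (rings 3/5/4; C8 and C9 α, C14 β, 4β-OTBS) | CC(C)(C)[Si](C)(C)O[C@H]1[C@H]2C[C@H]2[C@]2(C)CC(=O)[C@]12C=C
F7 | step 8 | 5(6)-ene of 12 (cyclohex-3-enone) | CC(C)(C)[Si](C)(C)O[C@H]1[C@H]2C[C@H]2[C@@]2(C)C1=CCC(=O)C2
F0 | step 6 | none | none
F8 | step 14 | C8 ethylene ketal of 12 | CC(C)(C)[Si](C)(C)O[C@H]1[C@H]2C[C@H]2[C@@]2(C)[C@H]1CCC1(OCCO1)C2
F9 | step 14 | 4β-alcohol of the ketal | O[C@H]1[C@H]2C[C@H]2[C@@]2(C)[C@H]1CCC1(OCCO1)C2
F10 | step 14 | C4 ketone of the ketal | O=C1[C@H]2C[C@H]2[C@@]2(C)[C@H]1CCC1(OCCO1)C2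
F11 | step 14 | 4(15)-methylene ketal | C=C1[C@H]2C[C@H]2[C@@]2(C)[C@H]1CCC1(OCCO1)C2
F12 | step 14 | 4(15)-methylene C8 ketone | C=C1[C@H]2C[C@H]2[C@@]2(C)[C@H]1CCC(=O)C2
F13 | step 14 | ethyl C7-propanoate of F12 (epimers at C7, C11) | C=C1[C@H]2C[C@H]2[C@@]2(C)[C@H]1CC(C(C)C(=O)OCC)C(=O)C2
F14 | step 14 | γ-keto acid from F13 | C=C1[C@H]2C[C@H]2[C@@]2(C)[C@H]1CC(C(C)C(=O)O)C(=O)C2
F15 | step 14 | 8(9)-enol lactone of F14 | C=C1[C@H]2C[C@H]2[C@@]2(C)[C@H]1CC1C(C)C(=O)OC1=C2
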